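**Plan**

- The ten-membered ring C1–C10 holds the 1,5-diene C10=C1–C2–C3–C4=C5 once the C1,C10-diol is traced back to an E olefin and the C3 ketone to its dioxolane. That diene is the cycloreversion retron of a bicyclo[2.2.0]hexane (cyclobutane C1–C2–C3–C4 fused along C1–C4 to cyclobutane C1–C4–C5–C10) fused to the six-membered ring C5–C10.
- Retrosynthesis: cut the diol C–O bonds, the angelate, C11=C13 and the lactone C12–O6; re-form C1–C4 and C5–C10; then cut C4–C5 and C1–C10 to a cyclohexenone (C5=C10, C6=O) and a cyclobutenone ketal (C1=C4).
- Forward: ring C5–C10 closes by intramolecular Horner–Wadsworth–Emmons olefination, C7 is alkylated, the [2+2] photocycloaddition joins the fragments, the lactone closes on O6, heating opens the bicyclohexane to the ten-membered ring, which is then functionalised.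
- Stereochemistry: C8 comes from a commercial (R)-3-silyloxyglutarate-derived phosphonate and directs trans alkylation at C7 and the face of the photocycloaddition; C6 follows from convex-face hydride delivery and lactonisation.
- The trans C7/C8 relationship is kept through the cycloreversion because it holds ring C5–C10 in the chair that should give C1=C10 E and C4=C5 Z; C8 is then inverted by oxidation/reduction so that O6, C11 and O8 are all cis, and C1/C10 come from ligand-matched syn-dihydroxylation.

Key step: step 7

Remark: target atom numbering (C1–C15, lactone carbons C11–C13) is used for every intermediate, and CIP descriptors of intermediates are given with these locants.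
Remark: phosphonate 1 (statin side-chain reagent), racemic 2-methylcyclobutanone and angelic acid are taken as purchasable.
Remark: the target is made and drawn as the open 3-keto-1,10-diol; a transannular hemiketal tautomer, if populated, would be in equilibrium with it.

Step 1
Reactants: 1 methyl (3R)-3-(tert-butyldimethylsilyloxy)-6-(dimethoxyphosphoryl)-5-oxohexanoate
Product: 2 (3R)-Weinreb amide of 1
Conditions: MeNHOMe·HCl (1.6 equiv), iPrMgCl (4.2 equiv), THF, −20 °C to 0 °C
Reagents that add atoms: N,O-dimethylhydroxylamine hydrochloride, CNOC.Cl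
Why: Ester aminolysis by the chloromagnesium amide (Weinreb amide formation) is selective because the first equivalent of Grignard reagent turns the β-ketophosphonate into an unreactive magnesium enolate, and the silyloxy stereocentre (C8) is not touched.

Step 2
Reactants: 2 (3R)-Weinreb amide
Product: 3 dimethyl [(4S)-4-(tert-butyldimethylsilyloxy)-2,6-dioxoheptyl]phosphonate
Conditions: MeMgBr (3.0 equiv), THF, −78 °C to 0 °C; aq. NH4Cl
Reagents that add atoms: methylmagnesium bromide, C[Mg]Br
Why: Weinreb ketone synthesis, in which the first equivalent deprotonates the β-ketophosphonate and the next forms a chelated tetrahedral intermediate that gives the methyl ketone (C10 and its methyl) only on work-up.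

Step 3
Reactants: 3 diketophosphonate
Product: 4 (5S)-5-(tert-butyldimethylsilyloxy)-3-methylcyclohex-2-en-1-one
Conditions: LiCl (1.5 equiv), iPr2NEt (1.2 equiv), MeCN, 23 °C
Reagents that add atoms: none
Why: Intramolecular Horner–Wadsworth–Emmons olefination under Masamune–Roush conditions generates only the phosphonate carbanion, which closes the six-membered ring onto the methyl ketone to form C5=C10 without β-elimination of the silyloxy group.

Step 4
Reactants: 4 (5S)-silyloxy enone; 5 methyl bromoacetate
Product: 6 methyl 2-[(1R,6S)-6-(tert-butyldimethylsilyloxy)-4-methyl-2-oxocyclohex-3-en-1-yl]acetate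
Conditions: LiN(iPr)2 (1.05 equiv), THF, −78 °C; then 5 (1.3 equiv), DMPU, −78 °C to −40 °C
Reagents that add atoms: none
Why: Kinetic α′-deprotonation gives the cross-conjugated lithium enolate and SN2 alkylation occurs anti to the adjacent silyloxy group (the known trans selectivity of 5-silyloxycyclohexenone enolates), setting C7 as R with the side chain trans to the C8 oxygen.

Step 5
Reactants: 7 2-methylcyclobutanone (racemic)
Product: 9 1-bromo-1-methyl-5,8-dioxaspiro[3.4]octane (racemic), via ketal 8 (not isolated)
Conditions: ethylene glycol (solvent), Br2 (1.0 equiv), 10 °C to 23 °C; Na2CO3 work-up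
Reagents that add atoms: ethylene glycol, OCCO; bromine, BrBr
Why: Ketalisation catalysed by the HBr formed in situ and α-bromination of the ketal through its more substituted enol ether place bromine on the methyl-bearing carbon.

Step 6
Reactants: 9 bromo ketal
Product: 10 1-methyl-5,8-dioxaspiro[3.4]oct-1-ene
Conditions: KOtBu (1.5 equiv), DMSO, 23 °C; distillation
Reagents that add atoms: none
Why: E2 dehydrobromination of a tertiary α-bromo ketal is the standard route to 2-alkylcycloalk-2-enone ketals, the endocyclic trisubstituted olefin being favoured over the exocyclic isomer under these equilibrating conditions.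

Step 7
Reactants: 6 alkylated enone (7R,8S); 10 cyclobutene ketal
Product: 11 cis,anti,cis tricyclic photoadduct (1R,4R,5R,7R,8S,10R)
Conditions: hν (350 nm, Pyrex), 10 (5 equiv), CH2Cl2 (0.03 M), −20 °C, argon
Reagents that add atoms: none
Why: The triplet enone of 6 adds stepwise to the strained cyclobutene 10 through a 1,4-diradical that closes after spin inversion, the classical enone–alkene [2+2] photocycloaddition, whose closest analogue is the addition of 1-methylcyclobutene to 3-methylcyclohexenones. The one new ring, cyclobutane C1–C4–C5–C10, closes by combination of the two radical termini; the short linkage forces cis fusion to the cyclohexanone at C5–C10, and the existing four-membered ring is necessarily cis at C1–C4. The two four-membered rings end up anti because the dioxolane-bearing ring approaches with its bulk turned away from C6 and C9. C10 and C5 are set by approach to the enone face opposite the C8 silyloxy group (axial-type bonding at C10 trans to the 5-substituent), and C1 and C4 follow from the cis, anti closure. The step needs head-to-head regiochemistry (C4–C5 and C1–C10), which the C10 methyl secures because the alternative would join the two quaternary carbons C4 and C10; the facial outcome matters only for the C6 reduction, since all four cyclobutane stereocentres are destroyed in step 9.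

Step 8
Reactants: 11 photoadduct
Product: 13 tetracyclic 12,6-lactone (6S,7S,8S), via hydroxy ester 12 (not isolated)
Conditions: Li[HB(sec-Bu)3] (1.2 equiv), THF, −78 °C to 23 °C; aq. NH4Cl
Reagents that add atoms: none
Why: Hydride reduction by a bulky borohydride from the convex face opposite the cyclobutane (the axial trajectory is blocked by C1) sets C6 as S with the alkoxide cis to the C7 side chain, and the alkoxide lactonises onto the methyl ester (5-exo-trig acyl substitution) on warming.

Step 9
Reactants: 13 tetracyclic lactone
Product: 14 ten-membered (1(10)E,4Z)-diene lactone (6S,7S,8S)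
Conditions: toluene (0.01 M, degassed), BHT (cat.), base-washed sealed tube, 180 °C, 2 h
Reagents that add atoms: none
Why: Thermal stepwise retro-[2+2] of the bicyclo[2.2.0]hexane (homolysis of the central C1–C4 bond, then β-scission of C5–C10 in a chair-like 1,4-diradical) is known to turn cis,anti,cis adducts of this type into E,Z-cyclodeca-1,5-dienes; the chair of ring C5–C10 that keeps C4 and the C10 methyl equatorial puts C9 equatorial and C6 axial on the diradical ring, which should translate into E at C1=C10 and Z at C4=C5, and having C6 at the alcohol (lactone) level avoids the Cope rearrangement expected for the dienone.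

Step 10
Reactants: 14 diene lactone
Product: 15 C11 dimethylaminomethyl lactone (Mannich base)
Conditions: LiN(iPr)2 (1.3 equiv), THF, −78 °C; then CH2=NMe2+ I− (3 equiv), −78 °C to 23 °C
Reagents that add atoms: N,N-dimethylmethyleneiminium iodide (Eschenmoser's salt), C=[N+](C)C.[I-]
Why: Aminomethylation of the lactone enolate (Mannich reaction) installs C13 as a masked α-methylene group that survives the hydride and acylation steps and keeps the later C8 ketone from being vinylogous to the lactone carbonyl; the C11 configuration is of no consequence.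

Step 11
Reactants: 15 Mannich base silyl ether
Product: 16 C8 alcohol (6S,7R,8S)
Conditions: Bu4NF (1.5 equiv), AcOH (1.5 equiv), THF, 0 °C to 23 °C
Reagents that add atoms: none
Why: Fluoride-mediated silyl ether cleavage buffered with acetic acid frees the C8 hydroxyl without exposing the lactone to a basic alkoxide.

Step 12
Reactants: 16 C8 alcohol (8S)
Product: 18 C8-inverted alcohol (6S,7R,8R), via ketone 17 (not isolated)
Conditions: Dess–Martin periodinane (1.5 equiv), NaHCO3, CH2Cl2, 0 °C; filtration; then Li[HB(sec-Bu)3] (1.2 equiv), THF, −78 °C; AcOH quench at −78 °C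
Reagents that add atoms: none
Why: Dess–Martin oxidation followed without purification by trialkylborohydride reduction inverts C8, the bulky hydride being expected to add to the ketone face remote from the C7–C11 bond of the cis-fused lactone (1,2-induction as in 2-substituted cycloalkanones) to give the alcohol cis to the lactone, while the low temperature and cold acidic quench protect the β-acyloxy ketone and prevent lactone migration.

Step 13
Reactants: 18 C8-inverted alcohol; 19 angelic acid
Product: 21 C8 angelate (6S,7R,8R), via mixed anhydride 20 (not isolated)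
Conditions: 19 (3 equiv), 2,4,6-trichlorobenzoyl chloride (3 equiv), Et3N (6 equiv), toluene, 23 °C; then 18, 60 °C
Reagents that add atoms: none
Why: Yamaguchi esterification through the 2,4,6-trichlorobenzoic mixed anhydride without a nucleophilic catalyst acylates the C8 hydroxyl with retention and is known to transfer the angelate group without isomerisation to tiglate.

Step 14
Reactants: 21 angelate Mannich base
Product: 23 α-methylene lactone (6S,7R,8R), via ammonium iodide 22 (not isolated)
Conditions: MeI (10 equiv), MeOH/CH2Cl2, 23 °C; then aq. NaHCO3, CH2Cl2, 23 °C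
Reagents that add atoms: none
Why: Quaternisation of the Mannich base and E1cB elimination of trimethylamine under bicarbonate unveil the α-methylene lactone under conditions that leave the angelate and the strained E olefin untouched.

Step 15
Reactants: 23 triene lactone
Product: 24 (1S,10S)-diol (1S,6S,7R,8R,10S)
Conditions: K2OsO2(OH)4 (5 mol %), (DHQ)2PHAL (10 mol %), N-methylmorpholine N-oxide (1.5 equiv), tBuOH/H2O 1:1, 0 °C; aq. Na2SO3
Reagents that add atoms: N-methylmorpholine N-oxide, C[N+]1([O-])CCOCC1; water, O
Why: Sharpless asymmetric dihydroxylation attacks the electron-rich trisubstituted E olefin C1=C10 in preference to the hindered Z olefin and the two conjugated olefins, syn addition to the E geometry gives the 1S,10S or 1R,10R pair, and the (DHQ)2PHAL ligand is the one whose mnemonic selects the face leading to 1S,10S.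

Step 16
Reactants: 24 diol ketal
Product: 25 target CNP0271189.1
Conditions: pyridinium p-toluenesulfonate (0.3 equiv), THF/H2O 4:1, 45 °C
Reagents that add atoms: water, O
Why: Acid-catalysed hydrolysis of the dioxolane, helped by the allylic stabilisation of the oxocarbenium ion, releases the C3 ketone in conjugation with the Z C4=C5 bond under conditions mild enough for the β-hydroxy ketone, the tertiary alcohol and both unsaturated esters.

**Compound list**

1 | methyl (3R)-3-(tert-butyldimethylsilyloxy)-6-(dimethoxyphosphoryl)-5-oxohexanoate | COC(=O)C[C@H](O[Si](C)(C)C(C)(C)C)CC(=O)CP(=O)(OC)OC | starting material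
2 | (3R)-3-(tert-butyldimethylsilyloxy)-6-(dimethoxyphosphoryl)-N-methoxy-N-methyl-5-oxohexanamide | CON(C)C(=O)C[C@H](O[Si](C)(C)C(C)(C)C)CC(=O)CP(=O)(OC)OC | intermediate
3 | dimethyl [(4S)-4-(tert-butyldimethylsilyloxy)-2,6-dioxoheptyl]phosphonate | CC(=O)C[C@H](O[Si](C)(C)C(C)(C)C)CC(=O)CP(=O)(OC)OC | intermediate
4 | (5S)-5-(tert-butyldimethylsilyloxy)-3-methylcyclohex-2-en-1-one | CC1=CC(=O)C[C@@H](O[Si](C)(C)C(C)(C)C)C1 | intermediate
5 | methyl bromoacetate | COC(=O)CBr | starting material
6 | methyl 2-[(1R,6S)-6-(tert-butyldimethylsilyloxy)-4-methyl-2-oxocyclohex-3-en-1-yl]acetate (C7 R, C8 S; side chain trans to OTBS) | CC1=CC(=O)[C@H](CC(=O)OC)[C@@H](O[Si](C)(C)C(C)(C)C)C1 | intermediate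
7 | 2-methylcyclobutanone (racemic) | CC1CCC1=O | starting material
8 | 1-methyl-5,8-dioxaspiro[3.4]octane (racemic) | CC1CCC12OCCO2 | intermediate
9 | 1-bromo-1-methyl-5,8-dioxaspiro[3.4]octane (racemic) | CC1(Br)CCC12OCCO2 | intermediate
10 | 1-methyl-5,8-dioxaspiro[3.4]oct-1-ene (2-methylcyclobut-2-enone ethylene ketal) | CC1=CCC12OCCO2 | intermediate
11 | cis,anti,cis tricyclo[4.4.0.0^2,5]decanone photoadduct: C6 ketone, C3 spiro-dioxolane, methyls on C4 and C10, CH2CO2Me on C7, OTBS on C8; (1R,4R,5R,7R,8S,10R); cyclobutane anti to OTBS, syn to the C7 side chain | O=C1[C@H](CC(=O)OC)[C@@H](O[Si](C)(C)C(C)(C)C)C[C@]2(C)[C@H]3CC4(OCCO4)[C@@]3(C)[C@H]12 | intermediate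
12 | C6 alcohol of 11 (6S; hydroxyl cis to the C7 side chain and to the cyclobutane) | O[C@@H]1[C@H](CC(=O)OC)[C@@H](O[Si](C)(C)C(C)(C)C)C[C@]2(C)[C@H]3CC4(OCCO4)[C@@]3(C)[C@H]12 | intermediate
13 | tetracyclic cis-fused 12,6-γ-lactone of 12; (1R,4R,5R,6S,7S,8S,10R); C8 OTBS trans to the lactone | O=C1C[C@@H]2[C@@H](O[Si](C)(C)C(C)(C)C)C[C@]3(C)[C@H]4CC5(OCCO5)[C@@]4(C)[C@@H]3[C@@H]2O1 | intermediate
14 | (1(10)E,4Z,6S,7S,8S)-8-(tert-butyldimethylsilyloxy)-3,3-(ethylenedioxy)-13-norgermacra-1(10),4-dien-12,6-olide | O=C1O[C@H]2/C=C(/C)C3(OCCO3)C/C=C(\C)C[C@H](O[Si](C)(C)C(C)(C)C)[C@H]2C1 | intermediate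
15 | (1(10)E,4Z,6S,7S,8S)-8-(tert-butyldimethylsilyloxy)-13-(dimethylamino)-3,3-(ethylenedioxy)germacra-1(10),4-dien-12,6-olide (C11 epimers) | O=C1O[C@H]2/C=C(/C)C3(OCCO3)C/C=C(\C)C[C@H](O[Si](C)(C)C(C)(C)C)[C@H]2C1CN(C)C | intermediate
16 | (1(10)E,4Z,6S,7R,8S)-13-(dimethylamino)-3,3-(ethylenedioxy)-8-hydroxygermacra-1(10),4-dien-12,6-olide (hydroxyl trans to the lactone) | O=C1O[C@H]2/C=C(/C)C3(OCCO3)C/C=C(\C)C[C@H](O)[C@H]2C1CN(C)C | intermediate
17 | (1(10)E,4Z,6S,7S)-13-(dimethylamino)-3,3-(ethylenedioxy)-8-oxogermacra-1(10),4-dien-12,6-olide | O=C1O[C@H]2/C=C(/C)C3(OCCO3)C/C=C(\C)CC(=O)[C@H]2C1CN(C)C | intermediate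
18 | (1(10)E,4Z,6S,7R,8R)-13-(dimethylamino)-3,3-(ethylenedioxy)-8-hydroxygermacra-1(10),4-dien-12,6-olide (hydroxyl cis to the lactone) | O=C1O[C@H]2/C=C(/C)C3(OCCO3)C/C=C(\C)C[C@@H](O)[C@H]2C1CN(C)C | intermediate
19 | angelic acid, (Z)-2-methylbut-2-enoic acid | C/C=C(/C)C(=O)O | starting material
20 | (Z)-2-methylbut-2-enoic 2,4,6-trichlorobenzoic anhydride | C/C=C(/C)C(=O)OC(=O)c1c(Cl)cc(Cl)cc1Cl | intermediate
21 | (1(10)E,4Z,6S,7R,8R)-8-angeloyloxy-13-(dimethylamino)-3,3-(ethylenedioxy)germacra-1(10),4-dien-12,6-olide | O=C1O[C@H]2/C=C(/C)C3(OCCO3)C/C=C(\C)C[C@@H](OC(=O)/C(C)=C\C)[C@H]2C1CN(C)C | intermediate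
22 | trimethylammonium iodide of 21 | O=C1O[C@H]2/C=C(/C)C3(OCCO3)C/C=C(\C)C[C@@H](OC(=O)/C(C)=C\C)[C@H]2C1C[N+](C)(C)C.[I-] | intermediate
23 | (1(10)E,4Z,6S,7R,8R)-8-angeloyloxy-3,3-(ethylenedioxy)germacra-1(10),4,11(13)-trien-12,6-olide | C=C1C(=O)O[C@H]2/C=C(/C)C3(OCCO3)C/C=C(\C)C[C@@H](OC(=O)/C(C)=C\C)[C@@H]12 | intermediate
24 | (1S,4Z,6S,7R,8R,10S)-8-angeloyloxy-3,3-(ethylenedioxy)-1,10-dihydroxygermacra-4,11(13)-dien-12,6-olide | C=C1C(=O)O[C@H]2/C=C(/C)C3(OCCO3)C[C@H](O)[C@@](C)(O)C[C@@H](OC(=O)/C(C)=C\C)[C@@H]12 | intermediate
25 | CNP0271189.1, (1S,4Z,6S,7R,8R,10S)-8-angeloyloxy-1,10-dihydroxy-3-oxogermacra-4,11(13)-dien-12,6-olide | C=C1C(=O)O[C@H]2/C=C(/C)C(=O)C[C@H](O)[C@@](C)(O)C[C@@H](OC(=O)/C(C)=C\C)[C@@H]12 | target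

**Step count and risks**

Total steps: 16. Longest linear sequence: 14 (steps 1–4 and 7–16).

Step 7 is at risk because the 1,4-diradical may close to the trans-fused ring junction at C5–C10, and enone dimerisation may compete with addition to the hindered trisubstituted cyclobutene. The fallback replaces kinetic control of the ring fusion by thermodynamic control: irradiation of 6 with 10 would then give the trans-fused C5 epimer of the photoadduct F1. Because C5 is α to the C6 ketone, brief equilibration of the crude adduct on basic Al2O3 in Et2O epimerises C5 to the less strained cis fusion and returns to the route at 11. C7, whose trans relationship to the silyloxy group is the stable one, is not expected to change.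

Step 9 is at risk because the diradical may fragment through the other chair, giving Z at C1=C10 and E at C4=C5, or the diene may undergo Cope rearrangement at the temperature at which it forms. The fallback moves the cycloreversion ahead of the lactonisation, so that ring C5–C10 is not distorted by the fused lactone and the substrate is the closest analogue of the known dienol-forming openings. It sets out from 11: reduction with Li[HB(sec-Bu)3] at −78 °C and trapping of the C6 alkoxide with Me3SiCl before warming gives the C6 trimethylsilyl ether of the hydroxy ester F2. Thermolysis as in step 9 gives the open ten-membered diene ester F3. K2CO3 in MeOH then cleaves the trimethylsilyl ether selectively and the cis hydroxy ester lactonises, rejoining the route at 14.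

Step 12 is at risk because hydride may be delivered to the wrong face of the flexible ten-membered ketone, or the β-acyloxy ketone may epimerise at C7 or eliminate before it is reduced. The fallback inverts C8 by substitution instead of by a redox pair: Mitsunobu esterification of 16 with angelic acid 19 (PPh3, DIAD, toluene, 0 °C to 23 °C) displaces the activated C8 oxygen with inversion and gives the angelate directly, returning to the route at 21. This fallback makes no compound outside the list (none, F0).

**Further compounds**

F1 | step 7 | trans-fused C5 epimer of photoadduct 11 | O=C1[C@H](CC(=O)OC)[C@@H](O[Si](C)(C)C(C)(C)C)C[C@]2(C)[C@H]3CC4(OCCO4)[C@@]3(C)[C@@H]12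
F2 | step 9 | C6 trimethylsilyl ether of hydroxy ester 12 | C[Si](C)(C)O[C@@H]1[C@H](CC(=O)OC)[C@@H](O[Si](C)(C)C(C)(C)C)C[C@]2(C)[C@H]3CC4(OCCO4)[C@@]3(C)[C@H]12
F3 | step 9 | ten-membered (1(10)E,4Z)-diene methyl ester with C6 OSiMe3, C8 OTBS and C3 dioxolane | COC(=O)C[C@H]1[C@@H](O[Si](C)(C)C)/C=C(/C)C2(OCCO2)C/C=C(\C)C[C@@H]1O[Si](C)(C)C(C)(C)C
F0 | step 12 | none | none
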